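**Plan**

1. Labdane numbering is used: decalin C1–C10, side chain C11–C16 on C9, C17 on C8. Retrosynthesis cuts O15–Si, then moves O7 back to C9 (1,3-transposition of a tertiary allylic alcohol) and cuts the C6–O acyl bond, then takes both ring-B oxygens back to O2 added across a 6,8-diene, then cuts C9–C11 (alkyl–alkenyl coupling).
2. Ring A is then cut at C1–C2 and C3–C4, which leaves ring B as a carvone-derived cyclohexenone and C2–C3 as a vinylphosphonium salt; C10–C1 and C10–CH3 are cut last (enolate alkylations).
3. Forward: (R)-carvone is ring B (its methyl is C17, its isopropenyl group becomes C4 with both methyls). C10 is made quaternary, ring A is annulated in step 4, the C11–C16 chain is joined at C9, and ring B is oxygenated last.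
4. Stereochemistry: C5 is bought with (R)-carvone; C10 follows from alkylation anti to the isopropenyl group; O2 adds to the α face and fixes C9–O, which a suprafacial transposition turns into 7α-OH; hydride from the α face gives 6β-O; the E alkene is bought.
5. Enabling feature: ring A (C1–C4) carries no functional group and C4 is a gem-dimethyl carbon on C5. An isopropenyl group on C5 is therefore a latent tertiary C4 radical, a formyl group on quaternary C10 is C1, the two arms are trans on ring B, and only the C2–C3 bridge is missing.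

Key step: step 4

Remark: compound 3 is carried as a mixture of C6 epimers (carvone numbering; major trans isomer drawn); both give enolate 4, so the mixture is of no consequence.

**Route**

Step 1
Reactants: 1 (R)-carvone
Product: 3 trans-6-methylcarvone, via lithium dienolate 2 (not isolated)
Conditions: LDA, THF, −78 °C; MeI, −78 → 0 °C
Reagents that add atoms: iodomethane, CI
Why: Kinetic α′-deprotonation of the enone gives the cross-conjugated lithium dienolate, which is methylated at carbon (enolate alkylation); the new centre is an epimer mixture that is erased in step 2.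

Step 2
Reactants: 3 trans-6-methylcarvone
Product: 5 (5S,6R)-6-(hydroxymethyl)-2,6-dimethyl-5-(prop-1-en-2-yl)cyclohex-2-en-1-one, via lithium enolate 4 (not isolated)
Conditions: LDA, THF, −78 → 0 °C; CH2O (gas, from cracked paraformaldehyde), −78 °C; AcOH
Reagents that add atoms: formaldehyde, C=O
Why: Aldol hydroxymethylation of the tetrasubstituted lithium enolate, which is attacked axially anti to the pseudoaxial isopropenyl group on the neighbouring carbon, so the quaternary centre (future C10) carries its methyl cis and its one-carbon arm trans to the isopropenyl group.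

Step 3
Reactants: 5 hydroxymethyl ketone
Product: 6 (1R,6S)-1,3-dimethyl-2-oxo-6-(prop-1-en-2-yl)cyclohex-3-ene-1-carbaldehyde
Conditions: Dess–Martin periodinane, CH2Cl2, 0 °C → rt
Reagents that add atoms: none
Why: Dess–Martin oxidation of the neopentyl primary alcohol under neutral conditions gives the non-enolisable β-keto aldehyde without retro-aldol cleavage or deformylation.

Step 4
Reactants: 6 keto aldehyde
Product: 9 (4aS,8aS)-2,5,5,8a-tetramethyl-4a,5,6,8a-tetrahydronaphthalen-1(4H)-one, via phosphonium bromide 7 (not isolated), via phosphonium ylide 8 (not isolated)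
Conditions: Fe(acac)3 (30 mol %), PhSiH3, vinyltriphenylphosphonium bromide (1.5 equiv), EtOH/(CH2OH)2, 40 °C; evaporate; KHMDS (1.1 equiv), THF, −78 → 0 °C
Reagents that add atoms: vinyltriphenylphosphonium bromide, C=C[P+](c1ccccc1)(c1ccccc1)c1ccccc1.[Br-]
Why: Proposed new method: hydrogen-atom transfer from an iron hydride to the electron-rich isopropenyl group gives the tertiary C4 radical, which adds (Giese addition) to the electron-poor vinylphosphonium salt and so forms C3–C4 and the gem-dimethyl carbon; the α-phosphonio radical is reduced by divalent iron and protonated to salt 7, and KHMDS then gives ylide 8, whose intramolecular Wittig reaction with the formyl group forms C1=C2 and expels Ph3PO, so the two-carbon unit enters without any group that must be removed later. The closest known reaction types are the iron-hydride-initiated Giese addition of alkene-derived tertiary radicals to acrylates, enals and vinyl sulfones (including its radical–polar crossover annulation form with aldol closure), the photoredox addition of alkyl radicals to vinylphosphonium salts that ends in a Wittig olefination, and the anionic Schweizer annulation. Ring A closes in the Wittig stage as a six-membered ring, by 6-exo addition of the ylide carbon to the formyl carbon and cycloreversion of the oxaphosphetane to the ring alkene. No new stereocentre is formed: C5 and C10 are already set, and the trans ring fusion follows because the isopropenyl-derived arm and the formyl group are trans on ring B. The step needs hydrogen-atom transfer to the 1,1-disubstituted alkene in preference to the trisubstituted enone alkene (secured by the far higher rate of electron-rich terminal alkenes), intermolecular capture of the hindered radical (excess acceptor; only four-membered or 5-endo ring closures are open to it), and attack of the ylide on the aldehyde and not on the hindered conjugated ketone; the non-nucleophilic base in THF avoids deformylation of the β-keto aldehyde.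

Step 5
Reactants: 9 ring-A dienone
Product: 10 (4aS,8aS)-2,5,5,8a-tetramethyl-4a,5,6,7,8,8a-hexahydronaphthalen-1(4H)-one
Conditions: H2 (1 atm), RhCl(PPh3)3 (10 mol %), benzene, rt
Reagents that add atoms: none
Why: Homogeneous hydrogenation with RhCl(PPh3)3 reduces the cis-disubstituted C1=C2 alkene and leaves the trisubstituted conjugated C7=C8 alkene, as in the selective hydrogenation of carvone at its isopropenyl group.

Step 6
Reactants: 10 bicyclic enone
Product: 12 (4aS,8aS)-2,5,5,8a-tetramethyl-4a,5,6,7,8,8a-hexahydronaphthalen-1-yl trifluoromethanesulfonate, via potassium dienolate 11 (not isolated)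
Conditions: KHMDS, THF, −78 °C; PhNTf2, −78 → 0 °C
Reagents that add atoms: N-phenylbis(trifluoromethanesulfonimide), FC(F)(F)S(=O)(=O)N(c1ccccc1)S(=O)(=O)C(F)(F)F
Why: C10 is quaternary, so the only acidic hydrogens are the γ-hydrogens on C6; KHMDS gives the through-conjugated dienolate, which is triflated on oxygen (dienyl triflate formation).

Step 7
Reactants: 13 (2E)-3-methylpent-2-en-4-yn-1-ol
Product: 14 tert-butyldimethyl{[(2E)-3-methylpent-2-en-4-yn-1-yl]oxy}silane
Conditions: TBSCl, imidazole, CH2Cl2, 0 °C → rt
Reagents that add atoms: tert-butyldimethylsilyl chloride, CC(C)(C)[Si](C)(C)Cl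
Why: Standard silylation of a primary allylic alcohol.

Step 8
Reactants: 14 enyne silyl ether
Product: 15 tert-butyldimethyl{[(2E)-3-methylpenta-2,4-dien-1-yl]oxy}silane
Conditions: H2 (1 atm, 1 equiv), Pd/CaCO3 poisoned with Pb(OAc)2 (Lindlar catalyst), quinoline, hexane, rt
Reagents that add atoms: none
Why: Lindlar semihydrogenation turns the terminal alkyne into a vinyl group and leaves the trisubstituted E alkene untouched.

Step 9
Reactants: 15 diene silyl ether; 12 dienyl triflate
Product: 17 (13E)-15-(tert-butyldimethylsilyloxy)labda-6,8,13-triene, via alkyl-9-BBN adduct 16 (not isolated)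
Conditions: 15, 9-BBN dimer, THF, 0 °C → rt; then 12, Pd(dppf)Cl2 (5 mol %), AsPh3, Cs2CO3, DMF/THF/H2O, rt → 50 °C
Reagents that add atoms: none
Why: 9-BBN adds to the monosubstituted end of the diene (boron on C11; the trisubstituted alkene is inert), and the B-alkyl Suzuki–Miyaura coupling with the dienyl triflate forms C9–C11 with all alkene geometries retained.

Step 10
Reactants: 17 triene
Product: 19 (13E)-15-(tert-butyldimethylsilyloxy)-9α-hydroxylabda-7,13-dien-6-one, via 6α,9α-endoperoxide 18 (not isolated)
Conditions: O2, tetraphenylporphyrin (cat.), visible light, CH2Cl2, −30 °C; then Et3N, 0 °C → rt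
Reagents that add atoms: dioxygen, O=O
Why: Singlet oxygen adds [4+2] across C6 and C9 of the homoannular diene from the α face (the β face is covered by the C10 and C4 β-methyl groups, as in sterol 5,7-dienes), and the Kornblum–DeLaMare rearrangement, in which Et3N removes the only hydrogen on a peroxide carbon (C6–H), gives the γ-hydroxy enone with C9–O α.

Step 11
Reactants: 19 γ-hydroxy enone
Product: 20 (13E)-15-(tert-butyldimethylsilyloxy)labda-7,13-diene-6β,9α-diol
Conditions: NaBH4, CeCl3·7H2O, MeOH, −40 °C
Reagents that add atoms: none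
Why: Luche 1,2-reduction; hydride attacks C6 from the α face because the β face is blocked by the syn-axial C10 and C4 β-methyl groups, which gives the 6β-alcohol.

Step 12
Reactants: 20 diol
Product: 21 (13E)-15-(tert-butyldimethylsilyloxy)-9α-hydroxylabda-7,13-dien-6β-yl 3-methylbutanoate
Conditions: 3-methylbutanoic anhydride, DMAP, Et3N, CH2Cl2, rt → 35 °C
Reagents that add atoms: 3-methylbutanoic anhydride, CC(C)CC(=O)OC(=O)CC(C)C
Why: DMAP-catalysed acylation reaches only the secondary 6β-hydroxyl; the tertiary C9 hydroxyl, which holds the future O7, is inert, so the two oxygens are told apart without a protecting group.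

Step 13
Reactants: 21 ester
Product: 22 (13E)-15-(tert-butyldimethylsilyloxy)-7α-hydroxylabda-8,13-dien-6β-yl 3-methylbutanoate
Conditions: O3ReOSiPh3 (5 mol %), Et2O, −50 → −20 °C
Reagents that add atoms: none
Why: Perrhenate-catalysed 1,3-transposition of the allylic alcohol by a suprafacial [3,3] shift of its perrhenate ester delivers the α oxygen from C9 to the α face of C7 (anti to the 6β ester), driven by the change from tertiary to secondary carbinol and from a trisubstituted to a tetrasubstituted alkene.

Step 14
Reactants: 22 silyl ether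
Product: 23 (13E)-7α,15-dihydroxylabda-8,13-dien-6β-yl 3-methylbutanoate (CNP0173680.1)
Conditions: HF·pyridine, pyridine, THF, 0 °C → rt
Reagents that add atoms: none
Why: Buffered fluoride cleavage of the primary silyl ether leaves the ester, the allylic alcohol and both alkenes intact.

**Compound list**

1 | (R)-(−)-carvone, (5R)-2-methyl-5-(prop-1-en-2-yl)cyclohex-2-en-1-one | CC1=CC[C@H](CC1=O)C(C)=C | starting material
2 | lithium dienolate of 1 (enolate towards C6, isopropenyl carbon as in 1) | [Li+].CC1=CC[C@@H](C(C)=C)C=C1[O-] | intermediate (not isolated)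
3 | trans-6-methylcarvone, (5R,6S)-2,6-dimethyl-5-(prop-1-en-2-yl)cyclohex-2-en-1-one | CC1=CC[C@@H](C(C)=C)[C@H](C)C1=O | intermediate
4 | lithium enolate of 3 (tetrasubstituted enolate, isopropenyl carbon as in 1) | [Li+].CC1=CC[C@@H](C(C)=C)C(C)=C1[O-] | intermediate (not isolated)
5 | (5S,6R)-6-(hydroxymethyl)-2,6-dimethyl-5-(prop-1-en-2-yl)cyclohex-2-en-1-one (CH2OH trans, CH3 cis to isopropenyl) | CC1=CC[C@@H](C(C)=C)[C@](C)(CO)C1=O | intermediate
6 | (1R,6S)-1,3-dimethyl-2-oxo-6-(prop-1-en-2-yl)cyclohex-3-ene-1-carbaldehyde | CC1=CC[C@@H](C(C)=C)[C@](C)(C=O)C1=O | intermediate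
7 | [3-(2-formyl-2,4-dimethyl-3-oxocyclohex-4-en-1-yl)-3-methylbutyl]triphenylphosphonium bromide (ring stereocentres as in 6) | CC1=CC[C@@H](C(C)(C)CC[P+](c2ccccc2)(c2ccccc2)c2ccccc2)[C@](C)(C=O)C1=O.[Br-] | intermediate (not isolated)
8 | triphenylphosphonium ylide derived from 7 | CC1=CC[C@@H](C(C)(C)C[CH-][P+](c2ccccc2)(c2ccccc2)c2ccccc2)[C@](C)(C=O)C1=O | intermediate (not isolated)
9 | (4aS,8aS)-2,5,5,8a-tetramethyl-4a,5,6,8a-tetrahydronaphthalen-1(4H)-one (decalin with C1=C2, C7=C8 and C9=O) | CC1=CC[C@H]2C(C)(C)CC=C[C@]2(C)C1=O | intermediate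
10 | (4aS,8aS)-2,5,5,8a-tetramethyl-4a,5,6,7,8,8a-hexahydronaphthalen-1(4H)-one (decalin with C7=C8 and C9=O) | CC1=CC[C@H]2C(C)(C)CCC[C@]2(C)C1=O | intermediate
11 | potassium dienolate of 10 (C9–O−, C8=C9, C6=C7) | [K+].CC1=C([O-])[C@@]2(C)CCCC(C)(C)[C@@H]2C=C1 | intermediate (not isolated)
12 | (4aS,8aS)-2,5,5,8a-tetramethyl-4a,5,6,7,8,8a-hexahydronaphthalen-1-yl trifluoromethanesulfonate (C9 triflate of the 6,8-diene) | CC1=C(OS(=O)(=O)C(F)(F)F)[C@@]2(C)CCCC(C)(C)[C@@H]2C=C1 | intermediate
13 | (2E)-3-methylpent-2-en-4-yn-1-ol | C#C/C(C)=C/CO | starting material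
14 | tert-butyldimethyl{[(2E)-3-methylpent-2-en-4-yn-1-yl]oxy}silane | C#C/C(C)=C/CO[Si](C)(C)C(C)(C)C | intermediate
15 | tert-butyldimethyl{[(2E)-3-methylpenta-2,4-dien-1-yl]oxy}silane | C=C/C(C)=C/CO[Si](C)(C)C(C)(C)C | intermediate
16 | 9-[(3E)-5-(tert-butyldimethylsilyloxy)-3-methylpent-3-en-1-yl]-9-borabicyclo[3.3.1]nonane | B1(CC/C(C)=C/CO[Si](C)(C)C(C)(C)C)C2CCCC1CCC2 | intermediate (not isolated)
17 | (13E)-15-(tert-butyldimethylsilyloxy)labda-6,8,13-triene | CC1=C(CC/C(C)=C/CO[Si](C)(C)C(C)(C)C)[C@@]2(C)CCCC(C)(C)[C@@H]2C=C1 | intermediate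
18 | (13E)-15-(tert-butyldimethylsilyloxy)-6α,9α-epidioxylabda-7,13-diene | CC1=C[C@@H]2OO[C@@]1(CC/C(C)=C/CO[Si](C)(C)C(C)(C)C)[C@@]3(C)CCCC(C)(C)[C@H]23 | intermediate (not isolated)
19 | (13E)-15-(tert-butyldimethylsilyloxy)-9α-hydroxylabda-7,13-dien-6-one | CC1=CC(=O)[C@H]2C(C)(C)CCC[C@]2(C)[C@@]1(O)CC/C(C)=C/CO[Si](C)(C)C(C)(C)C | intermediate
20 | (13E)-15-(tert-butyldimethylsilyloxy)labda-7,13-diene-6β,9α-diol | CC1=C[C@@H](O)[C@H]2C(C)(C)CCC[C@]2(C)[C@@]1(O)CC/C(C)=C/CO[Si](C)(C)C(C)(C)C | intermediate
21 | (13E)-15-(tert-butyldimethylsilyloxy)-9α-hydroxylabda-7,13-dien-6β-yl 3-methylbutanoate | CC1=C[C@@H](OC(=O)CC(C)C)[C@H]2C(C)(C)CCC[C@]2(C)[C@@]1(O)CC/C(C)=C/CO[Si](C)(C)C(C)(C)C | intermediate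
22 | (13E)-15-(tert-butyldimethylsilyloxy)-7α-hydroxylabda-8,13-dien-6β-yl 3-methylbutanoate | CC1=C(CC/C(C)=C/CO[Si](C)(C)C(C)(C)C)[C@@]2(C)CCCC(C)(C)[C@@H]2[C@H](OC(=O)CC(C)C)[C@H]1O | intermediate
23 | (13E)-7α,15-dihydroxylabda-8,13-dien-6β-yl 3-methylbutanoate (CNP0173680.1) | CC1=C(CC/C(C)=C/CO)[C@@]2(C)CCCC(C)(C)[C@@H]2[C@H](OC(=O)CC(C)C)[C@H]1O | target

**Step count and risks**

Total step count: 14. Longest linear sequence: 12 (steps 1–6 and 9–14 from (R)-carvone).

Steps most likely to fail:

Step 4 (Proposed new method). The hindered tertiary radical may be reduced before it adds to the vinylphosphonium salt, the α-phosphonio radical may not be reduced cleanly to the phosphonium stage, and the base stage may deformylate the β-keto aldehyde or start intermolecular olefination with excess reagent. The fallback uses known chemistry, sets out from 6 and comes back at 9. The same iron-hydride radical generation (Fe(acac)3, PhSiH3, EtOH/(CH2OH)2) is run with acrolein as the acceptor; the iron enolate formed after Giese addition closes ring A by aldol addition to the formyl group (radical–polar crossover annulation, still forming C3–C4 and C1–C2 in one operation) and gives the β-hydroxy aldehyde F1 as a diastereomer mixture. Acid-catalysed dehydration (p-TsOH, benzene, reflux) gives the enal F2, and decarbonylation with RhCl(PPh3)3 (toluene, reflux) gives 9.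

Step 13. The perrhenate ester may ionise in place of the concerted shift; participation of the neighbouring 6β-acyloxy group, loss of configuration at C7, acyl shift or elimination to a diene would follow. The fallback sets out from 19, comes back at 23 and uses no allylic transposition. SmI2 (THF/t-BuOH, −78 °C) removes the γ-hydroxyl of 19, and kinetic α-protonation of the samarium dienolate gives the β,γ-unsaturated ketone F3. KHMDS and 2-(phenylsulfonyl)-3-phenyloxaziridine hydroxylate the C6–C9 dienolate at C7 from the axial α face to give the hydroxy ketone F4, and TESOTf/2,6-lutidine gives the silyl ether F5. NaBH4 reduces C6=O from the α face to the 6β-alcohol F6; LiHMDS followed by 3-methylbutanoyl chloride acylates its alkoxide to the ester F7; HF·pyridine removes both silyl groups and gives 23.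

Step 12. Acylation of the 6β-hydroxyl, which sits between the syn-axial C10 and C4 β-methyl groups, may be slow or incomplete, and forcing conditions may dehydrate the allylic alcohols. The fallback sets out from 19, comes back at 21 and forms the ester in the reduction event. DIBAL-H (2.2 equiv, CH2Cl2, −78 °C) reduces the ketone from the α face to the bis(diisobutylaluminium) alkoxide F8, which is trapped in the same flask with 3-methylbutanoic anhydride, DMAP and pyridine (−78 → 0 °C). Only the secondary aluminium alkoxide is acylated, and work-up frees the tertiary alcohol of 21.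

Further compounds
F1 | step 4 | 1-hydroxy-2-formyl derivative of 10 (ring-A aldol adduct, C1/C2 diastereomer mixture) | CC1=CC[C@H]2C(C)(C)CC(C=O)C(O)[C@]2(C)C1=O
F2 | step 4 | 2-formyl derivative of 9 (ring-A enal, C1=C2–CHO) | CC1=CC[C@H]2C(C)(C)CC(C=O)=C[C@]2(C)C1=O
F3 | step 13 | (13E)-15-(tert-butyldimethylsilyloxy)labda-8,13-dien-6-one | CC1=C(CC/C(C)=C/CO[Si](C)(C)C(C)(C)C)[C@@]2(C)CCCC(C)(C)[C@@H]2C(=O)C1
F4 | step 13 | (13E)-15-(tert-butyldimethylsilyloxy)-7α-hydroxylabda-8,13-dien-6-one | CC1=C(CC/C(C)=C/CO[Si](C)(C)C(C)(C)C)[C@@]2(C)CCCC(C)(C)[C@@H]2C(=O)[C@H]1O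
F5 | step 13 | (13E)-15-(tert-butyldimethylsilyloxy)-7α-(triethylsilyloxy)labda-8,13-dien-6-one | CC1=C(CC/C(C)=C/CO[Si](C)(C)C(C)(C)C)[C@@]2(C)CCCC(C)(C)[C@@H]2C(=O)[C@H]1O[Si](CC)(CC)CC
F6 | step 13 | (13E)-15-(tert-butyldimethylsilyloxy)-7α-(triethylsilyloxy)labda-8,13-dien-6β-ol | CC1=C(CC/C(C)=C/CO[Si](C)(C)C(C)(C)C)[C@@]2(C)CCCC(C)(C)[C@@H]2[C@H](O)[C@H]1O[Si](CC)(CC)CC
F7 | step 13 | (13E)-15-(tert-butyldimethylsilyloxy)-7α-(triethylsilyloxy)labda-8,13-dien-6β-yl 3-methylbutanoate | CC1=C(CC/C(C)=C/CO[Si](C)(C)C(C)(C)C)[C@@]2(C)CCCC(C)(C)[C@@H]2[C@H](OC(=O)CC(C)C)[C@H]1O[Si](CC)(CC)CC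
F8 | step 12 | 6β,9α-bis(diisobutylaluminium) alkoxide of diol 20 | CC1=C[C@@H](O[Al](CC(C)C)CC(C)C)[C@H]2C(C)(C)CCC[C@]2(C)[C@@]1(O[Al](CC(C)C)CC(C)C)CC/C(C)=C/CO[Si](C)(C)C(C)(C)C
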